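The route rests on cutting the exocyclic bond between C3, the carbinol carbon of the γ-butyrolactone ring (O1–C2–C3–C4–C5), and the CH2 of the catechol arm. The precursor is the unprotected 3-hydroxy-4-(3,4-dimethoxybenzyl)lactone. It is available in two steps from an organocatalytic glyoxylate aldol in which only C4 has to be controlled. Double deprotonation flattens C3 into a C2=C3 enediolate, so both C3 epimers converge. The feature exploited is the C4 benzyl arm, which shields one face of the five-membered ring and sends the benzylic halide to the other. One operation joins the two halves and sets the tetrasubstituted C3 with its hydroxyl cis to the C4 arm, without hydroxyl protection.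

Key step: step 3

Assumption: the diarylprolinol of step 1 is taken to follow the hydrogen-bond-directed (proline-type) sense of induction, so its (R)-enantiomer is used; compounds 3–5 are drawn as the expected major anti-aldol series, and the minor carbinol epimer is carried along because step 3 erases that centre.

Step 1
Reactants: 1 3-(3,4-dimethoxyphenyl)propanal; 2 ethyl glyoxylate
Product: 3 ethyl (2S,3R)-4-(3,4-dimethoxyphenyl)-3-formyl-2-hydroxybutanoate
Conditions: (R)-α,α-bis[3,5-bis(trifluoromethyl)phenyl]-2-pyrrolidinemethanol (10 mol %), H2O (3 equiv), MeCN, rt; 2 used as its commercial toluene solution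
Reagents that add atoms: none
Why: Enamine-catalysed direct cross-aldol reaction of an enolisable aldehyde with the non-enolisable, highly electrophilic glyoxylate, in which the catalyst hydroxyl directs the glyoxylate onto one face of the (E)-enamine of 1, setting the formyl-bearing carbon (later C4) as R and giving mainly the anti carbinol, whose configuration does not matter later.

Step 2
Reactants: 3 ethyl (2S,3R)-4-(3,4-dimethoxyphenyl)-3-formyl-2-hydroxybutanoate
Product: 5 (3S,4S)-4-(3,4-dimethoxybenzyl)-3-hydroxydihydrofuran-2(3H)-one, via diol ester 4 (not isolated)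
Conditions: NaBH4, EtOH, −20 °C; then p-TsOH·H2O (cat.), CH2Cl2, rt
Reagents that add atoms: none
Why: Chemoselective borohydride reduction of the aldehyde beside the ester, run cold and promptly so that the α-formyl stereocentre does not epimerise, followed by acid-catalysed 5-exo-trig lactonisation of the γ-hydroxy ester with loss of ethanol, with no stereocentre made or touched.

Step 3
Reactants: 5 (3S,4S)-4-(3,4-dimethoxybenzyl)-3-hydroxydihydrofuran-2(3H)-one; 6 3,4-bis(benzyloxy)benzyl chloride
Product: 8 (3S,4S)-3-[3,4-bis(benzyloxy)benzyl]-4-(3,4-dimethoxybenzyl)-3-hydroxydihydrofuran-2(3H)-one, via dilithium enediolate 7 (not isolated)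
Conditions: LDA (2.3 equiv), THF–DMPU, −78 °C; then 6 (1.3 equiv), Bu4NI (10 mol %), −78 → −20 °C; aq. NH4Cl
Reagents that add atoms: none
Why: LDA removes first the O–H and then the C3–H proton, so that either C3 epimer of 5 collapses to the same planar dilithium enediolate 7 (C2=C3), whose C3 carbon displaces chloride from the benzylic carbon of 6 in an SN2 reaction. The closest known reaction types are the C-alkylation of α-hydroxy ester and α-hydroxy lactone dianions and the trans-selective benzylation of β-benzyl-γ-butyrolactone enolates. No ring is closed. The one new stereocentre, C3, is controlled by C4: the 3,4-dimethoxybenzyl arm covers one face of the flat five-membered enediolate, the electrophile enters from the other, and the two benzyl arms end up trans with the hydroxyl cis to the C4 arm, that is (3S,4S), whereas the reverse order (oxygenation of a dibenzyl lactone enolate) would put oxygen anti to that arm. The step needs C- over O-alkylation, which the far higher nucleophilicity of the electron-rich enediolate carbon towards a soft benzylic halide and the tight lithium binding of both oxygens should secure, and it needs to stop after one alkylation, which it should because 8 has no acidic C–H left and its hindered tertiary alkoxide is sluggish at −20 °C. C4 carries no acidic hydrogen and keeps its configuration.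

Step 4
Reactants: 8 (3S,4S)-3-[3,4-bis(benzyloxy)benzyl]-4-(3,4-dimethoxybenzyl)-3-hydroxydihydrofuran-2(3H)-one
Product: 9 (3S,4S)-3-(3,4-dihydroxybenzyl)-4-(3,4-dimethoxybenzyl)-3-hydroxydihydrofuran-2(3H)-one
Conditions: H2 (1 atm), 10% Pd/C, EtOAc–EtOH, rt; work-up under argon
Reagents that add atoms: none
Why: Catalytic hydrogenolysis of the two aryl benzyl ethers, to which the lactone, the methyl ethers, the non-benzylic tertiary alcohol and both stereocentres are inert.

Compound list
1 | 3-(3,4-dimethoxyphenyl)propanal | COc1ccc(CCC=O)cc1OC | starting material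
2 | ethyl glyoxylate | CCOC(=O)C=O | starting material
3 | ethyl (2S,3R)-4-(3,4-dimethoxyphenyl)-3-formyl-2-hydroxybutanoate | CCOC(=O)[C@@H](O)[C@H](C=O)Cc1ccc(OC)c(OC)c1 | intermediate
4 | ethyl (2S,3S)-4-(3,4-dimethoxyphenyl)-2-hydroxy-3-(hydroxymethyl)butanoate | CCOC(=O)[C@@H](O)[C@H](CO)Cc1ccc(OC)c(OC)c1 | intermediate
5 | (3S,4S)-4-(3,4-dimethoxybenzyl)-3-hydroxydihydrofuran-2(3H)-one | COc1ccc(C[C@H]2COC(=O)[C@H]2O)cc1OC | intermediate
6 | 3,4-bis(benzyloxy)benzyl chloride | ClCc1ccc(OCc2ccccc2)c(OCc2ccccc2)c1 | starting material
7 | dilithium (S)-4-(3,4-dimethoxybenzyl)-4,5-dihydrofuran-2,3-diolate | [Li+].[Li+].COc1ccc(C[C@H]2COC([O-])=C2[O-])cc1OC | intermediate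
8 | (3S,4S)-3-[3,4-bis(benzyloxy)benzyl]-4-(3,4-dimethoxybenzyl)-3-hydroxydihydrofuran-2(3H)-one | COc1ccc(C[C@H]2COC(=O)[C@]2(O)Cc2ccc(OCc3ccccc3)c(OCc3ccccc3)c2)cc1OC | intermediate
9 | (3S,4S)-3-(3,4-dihydroxybenzyl)-4-(3,4-dimethoxybenzyl)-3-hydroxydihydrofuran-2(3H)-one | COc1ccc(C[C@H]2COC(=O)[C@]2(O)Cc2ccc(O)c(O)c2)cc1OC | target

Total step count: 4
Longest linear sequence: 4 steps (1 → 3 → 5 → 8 → 9)

Steps most likely to fail

Step 3. The second deprotonation may stay incomplete. The oxygens may be alkylated in competition with carbon. The enediolate may also decay, by oxidation with traces of air or by ketene-type ring opening on warming, before the chloride has reacted. The fallback gives up the unprotected dianion. It sets out from 5 and comes back at 9. Benzyl 2,2,2-trichloroacetimidate with catalytic TfOH (non-basic, so the lactone stays closed) should give the benzyl ether (3S,4S)-3-(benzyloxy)-4-(3,4-dimethoxybenzyl)dihydrofuran-2(3H)-one F1. Ordinary mono-enolisation (LiHMDS, THF, −78 °C) and alkylation with 6, again anti to the C4 arm, should give the tribenzyl compound (3S,4S)-3-(benzyloxy)-3-[3,4-bis(benzyloxy)benzyl]-4-(3,4-dimethoxybenzyl)dihydrofuran-2(3H)-one F2. The conditions of step 4 then remove all three benzyl groups in one operation to give 9.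

Step 1. Self-aldolisation of 1 may compete with the cross-aldol. The polymeric glyoxylate may be released too slowly. Reversible enamine formation at the product stage may erode the configuration at the formyl-bearing carbon. The fallback replaces catalyst control by auxiliary control. It sets out from 1 (with 2) and comes back at 7.
- Pinnick oxidation of 1 gives 3-(3,4-dimethoxyphenyl)propanoic acid F3.
- Coupling of F3 (DCC, DMAP) with (R)-4-benzyloxazolidin-2-one gives the imide (R)-4-benzyl-3-[3-(3,4-dimethoxyphenyl)propanoyl]oxazolidin-2-one F4.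
- An Evans syn-aldol reaction (Bu2BOTf, i-Pr2NEt, CH2Cl2, −78 °C, then freshly cracked 2) should fix the benzyl-bearing carbon. It gives ethyl (2R,3R)-3-{[(4R)-4-benzyl-2-oxooxazolidin-3-yl]carbonyl}-4-(3,4-dimethoxyphenyl)-2-hydroxybutanoate F5.
- NaBH4 in THF–H2O cleaves the imide reductively, and the freed primary alcohol closes onto the ethyl ester. The product is the trans lactone (3R,4S)-4-(3,4-dimethoxybenzyl)-3-hydroxydihydrofuran-2(3H)-one F6, the C3 epimer of 5.
- Under the conditions of step 3, F6 is deprotonated to the same enediolate 7.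

Step 2. The basic borohydride medium may cause epimerisation or retro-aldol cleavage of the β-hydroxy aldehyde. The activated α-hydroxy ester or lactone may also be over-reduced. The fallback takes a redox detour. It sets out from 3 and comes back at 4. Pinnick oxidation (NaClO2, NaH2PO4, 2-methyl-2-butene, t-BuOH–H2O, weakly acidic) turns the labile aldehyde into the configurationally robust half ester (2R,3S)-2-(3,4-dimethoxybenzyl)-4-ethoxy-3-hydroxy-4-oxobutanoic acid F7. BH3·SMe2 (THF, 0 °C) then reduces the free acid chemoselectively beside the ester to 4, which lactonises to 5 as in step 2.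

Further compounds
F1 | step 3 | (3S,4S)-3-(benzyloxy)-4-(3,4-dimethoxybenzyl)dihydrofuran-2(3H)-one | COc1ccc(C[C@H]2COC(=O)[C@H]2OCc2ccccc2)cc1OC
F2 | step 3 | (3S,4S)-3-(benzyloxy)-3-[3,4-bis(benzyloxy)benzyl]-4-(3,4-dimethoxybenzyl)dihydrofuran-2(3H)-one | COc1ccc(C[C@H]2COC(=O)[C@]2(OCc2ccccc2)Cc2ccc(OCc3ccccc3)c(OCc3ccccc3)c2)cc1OC
F3 | step 1 | 3-(3,4-dimethoxyphenyl)propanoic acid | COc1ccc(CCC(=O)O)cc1OC
F4 | step 1 | (R)-4-benzyl-3-[3-(3,4-dimethoxyphenyl)propanoyl]oxazolidin-2-one | COc1ccc(CCC(=O)N2[C@H](Cc3ccccc3)COC2=O)cc1OC
F5 | step 1 | ethyl (2R,3R)-3-{[(4R)-4-benzyl-2-oxooxazolidin-3-yl]carbonyl}-4-(3,4-dimethoxyphenyl)-2-hydroxybutanoate | CCOC(=O)[C@H](O)[C@H](C(=O)N1[C@H](Cc2ccccc2)COC1=O)Cc1ccc(OC)c(OC)c1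
F6 | step 1 | (3R,4S)-4-(3,4-dimethoxybenzyl)-3-hydroxydihydrofuran-2(3H)-one | COc1ccc(C[C@H]2COC(=O)[C@@H]2O)cc1OC
F7 | step 2 | (2R,3S)-2-(3,4-dimethoxybenzyl)-4-ethoxy-3-hydroxy-4-oxobutanoic acid | CCOC(=O)[C@@H](O)[C@H](C(=O)O)Cc1ccc(OC)c(OC)c1
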